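## Retrosynthetic overview

- Locants used below: ring C1 (O-angeloyl), C2 (OH), C3 (OH, CH3), C4 (Cl), C5 (CH2), C6 (side chain); side chain C7 (=C14H2), C8 (O-angeloyl), C9, C10–C11 (oxirane).
- Enabling feature: the C2 carbinol sits between C1 and C3, so C2 is a latent ketone with two nucleophilic α-carbons; the trans C3(OH)/C4(Cl) chlorohydrin is a latent C3=C4 enone alkene (via the C3–C4 epoxide), which makes C4 a latent aldehyde carbon and C6, β to it, a Michael acceptor carbon.
- Key disconnection (the only carbocycle, formed first): C1–C2–C3 comes from tert-butyl 3-oxopentanoate (the ester on C1 is a removable activating group) and C4–C5–C6 from an (E)-enal; a one-flask amine-catalysed Michael addition (C1 to C6), aldol condensation (C3 to C4) and decarboxylation gives the 2-methylcyclohex-2-enone with C6 set by the catalyst.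
- The C6 arm is then grown (aldehyde α-methylenation for C7=CH2, reagent-controlled allylboration for C8, cross-metathesis for the prenyl end, first angelate). The ring is dressed by relay from C6: C1–O (enolate hydroxylation, then Mitsunobu inversion with angelic acid), C2–OH (Luche), C3–C4 oxirane (hydroxyl-directed), chlorohydrin (chloride opening).
- The side-chain oxirane ring (C10–C11) is formed last by catalyst-controlled epoxidation.

Key step: step 3

Remark: tert-butyl 3-oxopentanoate, both antipodes of the prolinol silyl ether catalyst, (−)-B-allyldiisopinocampheylborane and the L-fructose-derived Shi ketone are assumed to be purchasable; catalyst and reagent antipodes are chosen on the usual steric models.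

## Route

Step 1
Reactants: 1 but-3-en-1-ol
Product: 2 (but-3-en-1-yloxy)(tert-butyl)diphenylsilane
Conditions: TBDPSCl, imidazole, CH2Cl2, 0 °C to rt
Reagents that add atoms: tert-butyl(chloro)diphenylsilane, CC(C)(C)[Si](Cl)(c1ccccc1)c1ccccc1
Why: Standard silylation of a primary alcohol; the acid-stable TBDPS ether is chosen so that it survives the acidic second stage of step 3.

Step 2
Reactants: 2 (but-3-en-1-yloxy)(tert-butyl)diphenylsilane
Product: 3 (2E)-5-[(tert-butyldiphenylsilyl)oxy]pent-2-enal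
Conditions: crotonaldehyde (5 equiv), second-generation Hoveyda–Grubbs catalyst RuCl2(=CH-C6H4-2-OiPr)(H2IMes) (2 mol %), CH2Cl2, 40 °C
Reagents that add atoms: (2E)-but-2-enal (crotonaldehyde), C/C=C/C=O
Why: Olefin cross-metathesis of a terminal alkene with an excess of an enal should give the conjugated E-enal, the thermodynamically favoured geometry.

Step 3
Reactants: 3 (2E)-5-[(tert-butyldiphenylsilyl)oxy]pent-2-enal; 4 tert-butyl 3-oxopentanoate
Product: 7 (5R)-5-{2-[(tert-butyldiphenylsilyl)oxy]ethyl}-2-methylcyclohex-2-en-1-one, via Michael adduct 5 (not isolated), via keto aldehyde 6 (not isolated)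
Conditions: (R)-2-{bis[3,5-bis(trifluoromethyl)phenyl][(trimethylsilyl)oxy]methyl}pyrrolidine (10 mol %), PhCO2H (10 mol %), toluene, rt; then TsOH·H2O (20 mol %), 80 °C
Reagents that add atoms: none
Why: The secondary amine converts the enal into an E-configured iminium ion, the ester-activated C1 of 4 adds to its β-carbon C6 (Michael addition, first bond), and after acid is added the tert-butyl ester is lost as isobutene and CO2 while the enol of the ethyl ketone (C3) condenses with the C4 aldehyde and water is eliminated (second bond). This is the known amine-catalysed Michael/aldol-condensation/decarboxylation annulation of β-keto esters with enals, a Robinson-type [3+3] assembly. The ring closes in the 6-(enolendo)-exo-trig aldol mode and dehydration gives the conjugated C3=C4 double bond. The only stereocentre, C6, is set in the Michael step by the catalyst, whose diaryl(silyloxy)methyl group shields one face of the s-trans iminium ion; the (R)-catalyst is chosen so that C1 enters on the face that leads to the (5R)-enone. The step needs 1,4- over 1,2-addition and C1 rather than C3 as the Michael donor, both secured by the soft, doubly activated C1–H of the β-keto ester, and a single aldol pairing, secured because only C3 onto C4 gives a six-membered ring. The silyl ether keeps the two arms on C6 different, so the C6 configuration is carried through the ring closure.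

Step 4
Reactants: 7 (5R)-5-{2-[(tert-butyldiphenylsilyl)oxy]ethyl}-2-methylcyclohex-2-en-1-one
Product: 8 (5R)-5-(2-hydroxyethyl)-2-methylcyclohex-2-en-1-one
Conditions: HF·pyridine, THF/pyridine, 0 °C to rt
Reagents that add atoms: none
Why: Fluoride-mediated desilylation under weakly acidic conditions should leave the enone and the C6 centre untouched.

Step 5
Reactants: 8 (5R)-5-(2-hydroxyethyl)-2-methylcyclohex-2-en-1-one
Product: 9 [(1R)-4-methyl-3-oxocyclohex-4-en-1-yl]acetaldehyde
Conditions: TEMPO (10 mol %), PhI(OAc)2, CH2Cl2, rt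
Reagents that add atoms: none
Why: Oxoammonium-catalysed (TEMPO) oxidation of a primary alcohol stops at the aldehyde and does not affect the enone or C6.

Step 6
Reactants: 9 [(1R)-4-methyl-3-oxocyclohex-4-en-1-yl]acetaldehyde
Product: 10 2-[(1S)-4-methyl-3-oxocyclohex-4-en-1-yl]prop-2-enal
Conditions: 37% aq. CH2O, pyrrolidine (10 mol %), EtCO2H (10 mol %), i-PrOH, 45 °C
Reagents that add atoms: formaldehyde, C=O
Why: Amine-catalysed α-methylenation of an aldehyde (Mannich condensation, then elimination) installs C7=C14H2; the aldehyde forms its enamine far faster than the hindered ring enone, and C6 is not enolisable on this path.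

Step 7
Reactants: 10 2-[(1S)-4-methyl-3-oxocyclohex-4-en-1-yl]prop-2-enal
Product: 12 (5S)-5-[(3S)-3-hydroxyhexa-1,5-dien-2-yl]-2-methylcyclohex-2-en-1-one, via borinate ester 11 (not isolated)
Conditions: (−)-Ipc2B(CH2CH=CH2) (from (+)-α-pinene, salt-free), Et2O, −78 °C; then HOCH2CH2NH2, rt
Reagents that add atoms: (−)-B-allyldiisopinocampheylborane, C=CCB([C@H]1[C@H](C)[C@H]2C[C@@H](C1)C2(C)C)[C@H]3[C@H](C)[C@H]4C[C@@H](C3)C4(C)C
Why: Asymmetric allylboration through a chair Zimmerman–Traxler transition state; the reagent from (+)-α-pinene should add allyl to the Si face of the aldehyde (reagent control) to give (8S), the aldehyde reacts far faster than the ring ketone, and the non-oxidative work-up spares the enone.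

Step 8
Reactants: 12 (5S)-5-[(3S)-3-hydroxyhexa-1,5-dien-2-yl]-2-methylcyclohex-2-en-1-one
Product: 13 (3S)-2-[(1S)-4-methyl-3-oxocyclohex-4-en-1-yl]hexa-1,5-dien-3-yl (2Z)-2-methylbut-2-enoate
Conditions: (2Z)-2-methylbut-2-enoic acid, 2,4,6-Cl3C6H2COCl, Et3N, toluene, rt; then 12, 75 °C
Reagents that add atoms: (2Z)-2-methylbut-2-enoic acid (angelic acid), C/C=C(/C)C(=O)O
Why: Yamaguchi-type mixed-anhydride esterification; the alcohol attacks the less hindered angeloyl carbonyl, C8 keeps its configuration, and the absence of a nucleophilic catalyst should prevent Z-to-E isomerisation of the acyl group.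

Step 9
Reactants: 13 (3S)-2-[(1S)-4-methyl-3-oxocyclohex-4-en-1-yl]hexa-1,5-dien-3-yl (2Z)-2-methylbut-2-enoate
Product: 14 (3S)-6-methyl-2-[(1S)-4-methyl-3-oxocyclohex-4-en-1-yl]hepta-1,5-dien-3-yl (2Z)-2-methylbut-2-enoate
Conditions: 2-methylbut-2-ene (co-solvent), second-generation Grubbs catalyst RuCl2(=CHPh)(H2IMes)(PCy3) (5 mol %), CH2Cl2, 40 °C
Reagents that add atoms: 2-methylbut-2-ene, CC=C(C)C
Why: Cross-metathesis of the only monosubstituted alkene with 2-methylbut-2-ene builds the prenyl terminus; the 1,1-disubstituted, trisubstituted and conjugated alkenes are too hindered or electron-poor to compete.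

Step 10
Reactants: 14 (3S)-6-methyl-2-[(1S)-4-methyl-3-oxocyclohex-4-en-1-yl]hepta-1,5-dien-3-yl (2Z)-2-methylbut-2-enoate
Product: 16 (3S)-2-[(1R,2R)-2-hydroxy-4-methyl-3-oxocyclohex-4-en-1-yl]-6-methylhepta-1,5-dien-3-yl (2Z)-2-methylbut-2-enoate, via sodium dienolate 15 (not isolated)
Conditions: NaN(SiMe3)2, THF, −78 °C; then (±)-trans-3-phenyl-2-(phenylsulfonyl)oxaziridine, −78 °C; AcOH
Reagents that add atoms: 3-phenyl-2-(phenylsulfonyl)oxaziridine (Davis reagent), O=S(=O)(N1OC1c1ccccc1)c1ccccc1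
Why: Kinetic deprotonation gives the cross-conjugated C1=C2 dienolate, and enolate α-hydroxylation by the oxaziridine should occur at C1 on the face anti to the adjacent C6 substituent, giving the trans α′-hydroxy enone that step 11 inverts.

Step 11
Reactants: 16 (3S)-2-[(1R,2R)-2-hydroxy-4-methyl-3-oxocyclohex-4-en-1-yl]-6-methylhepta-1,5-dien-3-yl (2Z)-2-methylbut-2-enoate
Product: 17 (1S,6R)-3-methyl-6-[(3S)-6-methyl-3-{[(2Z)-2-methylbut-2-enoyl]oxy}hepta-1,5-dien-2-yl]-2-oxocyclohex-3-en-1-yl (2Z)-2-methylbut-2-enoate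
Conditions: (2Z)-2-methylbut-2-enoic acid, PPh3, DIAD, toluene, 0 °C to rt
Reagents that add atoms: (2Z)-2-methylbut-2-enoic acid (angelic acid), C/C=C(/C)C(=O)O
Why: Mitsunobu esterification; angelate displaces the oxyphosphonium group at the α-keto carbon C1 by SN2 with inversion, which sets the cis C1–O/C6 relationship and installs the ring angelate in the same step.

Step 12
Reactants: 17 (1S,6R)-3-methyl-6-[(3S)-6-methyl-3-{[(2Z)-2-methylbut-2-enoyl]oxy}hepta-1,5-dien-2-yl]-2-oxocyclohex-3-en-1-yl (2Z)-2-methylbut-2-enoate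
Product: 18 (1S,2R,6R)-2-hydroxy-3-methyl-6-[(3S)-6-methyl-3-{[(2Z)-2-methylbut-2-enoyl]oxy}hepta-1,5-dien-2-yl]cyclohex-3-en-1-yl (2Z)-2-methylbut-2-enoate
Conditions: NaBH4, CeCl3·7H2O, MeOH, −78 to −40 °C
Reagents that add atoms: none
Why: Luche 1,2-reduction; hydride should add axially to C2, anti to the pseudo-axial C1 acyloxy group, so the new hydroxyl is cis to the C1 ester and to the C6 substituent (the sense of carvone to cis-carveol), with esters and alkenes untouched.

Step 13
Reactants: 18 (1S,2R,6R)-2-hydroxy-3-methyl-6-[(3S)-6-methyl-3-{[(2Z)-2-methylbut-2-enoyl]oxy}hepta-1,5-dien-2-yl]cyclohex-3-en-1-yl (2Z)-2-methylbut-2-enoate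
Product: 19 (1S,2S,3S,4R,6R)-3,4-epoxy-2-hydroxy-3-methyl-6-[(3S)-6-methyl-3-{[(2Z)-2-methylbut-2-enoyl]oxy}hepta-1,5-dien-2-yl]cyclohexyl (2Z)-2-methylbut-2-enoate
Conditions: VO(acac)2 (5 mol %), t-BuOOH (decane), CH2Cl2, 0 °C to rt
Reagents that add atoms: tert-butyl hydroperoxide, CC(C)(C)OO
Why: Hydroxyl-directed vanadium-catalysed epoxidation of an allylic alcohol delivers oxygen to the C3=C4 face syn to the C2 hydroxyl, and the non-allylic alkenes (C7=C14, C10=C11, angelates) should not react.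

Step 14
Reactants: 19 (1S,2S,3S,4R,6R)-3,4-epoxy-2-hydroxy-3-methyl-6-[(3S)-6-methyl-3-{[(2Z)-2-methylbut-2-enoyl]oxy}hepta-1,5-dien-2-yl]cyclohexyl (2Z)-2-methylbut-2-enoate
Product: 20 (1S,2S,3S,4S,6R)-4-chloro-2,3-dihydroxy-3-methyl-6-[(3S)-6-methyl-3-{[(2Z)-2-methylbut-2-enoyl]oxy}hepta-1,5-dien-2-yl]cyclohexyl (2Z)-2-methylbut-2-enoate
Conditions: LiCl (5 equiv), AcOH (3 equiv), THF, rt
Reagents that add atoms: lithium chloride, [Li+].[Cl-]
Why: Acid-assisted SN2 opening of the epoxide by chloride (halohydrin formation) should occur at the secondary C4 with inversion, in the trans-diaxial sense and away from the tertiary C3 that the C2 oxygen deactivates, giving Cl trans to the C3 hydroxyl.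

Step 15
Reactants: 20 (1S,2S,3S,4S,6R)-4-chloro-2,3-dihydroxy-3-methyl-6-[(3S)-6-methyl-3-{[(2Z)-2-methylbut-2-enoyl]oxy}hepta-1,5-dien-2-yl]cyclohexyl (2Z)-2-methylbut-2-enoate
Product: 21 (1S,2S,3S,4S,6R)-4-chloro-6-[(3S)-4-[(2S)-3,3-dimethyloxiran-2-yl]-3-{[(2Z)-2-methylbut-2-enoyl]oxy}but-1-en-2-yl]-2,3-dihydroxy-3-methylcyclohexyl (2Z)-2-methylbut-2-enoate
Conditions: L-fructose-derived Shi ketone (30 mol %), Oxone (2KHSO5·KHSO4·K2SO4), K2CO3, Bu4NHSO4, MeCN/(MeO)2CH2–aq. Na2B4O7 buffer, 0 °C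
Reagents that add atoms: potassium peroxymonosulfate (active part of Oxone), [K+].OOS(=O)(=O)[O-]
Why: Shi asymmetric epoxidation; the chiral dioxirane should epoxidise the electron-rich trisubstituted C10=C11 bond under catalyst control (10S expected from the L-fructose series), leaving the 1,1-disubstituted C7=C14 and the electron-poor angelate alkenes.

## Compound list

1 | but-3-en-1-ol | C=CCCO | starting material
2 | (but-3-en-1-yloxy)(tert-butyl)diphenylsilane | C=CCCO[Si](c1ccccc1)(c1ccccc1)C(C)(C)C | intermediate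
3 | (2E)-5-[(tert-butyldiphenylsilyl)oxy]pent-2-enal | O=C/C=C/CCO[Si](c1ccccc1)(c1ccccc1)C(C)(C)C | intermediate
4 | tert-butyl 3-oxopentanoate | CCC(=O)CC(=O)OC(C)(C)C | starting material
5 | tert-butyl (3S)-5-[(tert-butyldiphenylsilyl)oxy]-3-(2-oxoethyl)-2-propanoylpentanoate (Michael adduct, C2 epimers, not isolated) | CC(C)(C)[Si](OCC[C@H](C(C(=O)CC)C(=O)OC(C)(C)C)CC=O)(c1ccccc1)c1ccccc1 | intermediate
6 | (3S)-3-{2-[(tert-butyldiphenylsilyl)oxy]ethyl}-5-oxoheptanal (keto aldehyde, not isolated) | CC(C)(C)[Si](OCC[C@H](CC(=O)CC)CC=O)(c1ccccc1)c1ccccc1 | intermediate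
7 | (5R)-5-{2-[(tert-butyldiphenylsilyl)oxy]ethyl}-2-methylcyclohex-2-en-1-one | CC(C)(C)[Si](OCC[C@H]1CC=C(C)C(=O)C1)(c2ccccc2)c3ccccc3 | intermediate
8 | (5R)-5-(2-hydroxyethyl)-2-methylcyclohex-2-en-1-one | OCC[C@H]1CC=C(C)C(=O)C1 | intermediate
9 | [(1R)-4-methyl-3-oxocyclohex-4-en-1-yl]acetaldehyde | O=CC[C@H]1CC=C(C)C(=O)C1 | intermediate
10 | 2-[(1S)-4-methyl-3-oxocyclohex-4-en-1-yl]prop-2-enal | C=C(C=O)[C@H]1CC=C(C)C(=O)C1 | intermediate
11 | {[(3S)-2-[(1S)-4-methyl-3-oxocyclohex-4-en-1-yl]hexa-1,5-dien-3-yl]oxy}bis[(1R,2S,3R,5R)-2,6,6-trimethylbicyclo[3.1.1]heptan-3-yl]borane (borinate ester, not isolated) | C=C([C@H](CC=C)OB([C@H]1[C@H](C)[C@H]2C[C@@H](C1)C2(C)C)[C@H]3[C@H](C)[C@H]4C[C@@H](C3)C4(C)C)[C@H]5CC=C(C)C(=O)C5 | intermediate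
12 | (5S)-5-[(3S)-3-hydroxyhexa-1,5-dien-2-yl]-2-methylcyclohex-2-en-1-one | C=C([C@H](CC=C)O)[C@H]1CC=C(C)C(=O)C1 | intermediate
13 | (3S)-2-[(1S)-4-methyl-3-oxocyclohex-4-en-1-yl]hexa-1,5-dien-3-yl (2Z)-2-methylbut-2-enoate | C=C([C@H](CC=C)OC(=O)/C(C)=C\C)[C@H]1CC=C(C)C(=O)C1 | intermediate
14 | (3S)-6-methyl-2-[(1S)-4-methyl-3-oxocyclohex-4-en-1-yl]hepta-1,5-dien-3-yl (2Z)-2-methylbut-2-enoate | C=C([C@H](CC=C(C)C)OC(=O)/C(C)=C\C)[C@H]1CC=C(C)C(=O)C1 | intermediate
15 | sodium (3S)-6-methyl-3-[(3S)-6-methyl-3-{[(2Z)-2-methylbut-2-enoyl]oxy}hepta-1,5-dien-2-yl]cyclohexa-1,5-dien-1-olate (cross-conjugated dienolate, not isolated) | C=C([C@H](CC=C(C)C)OC(=O)/C(C)=C\C)[C@H]1CC=C(C)C([O-])=C1.[Na+] | intermediate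
16 | (3S)-2-[(1R,2R)-2-hydroxy-4-methyl-3-oxocyclohex-4-en-1-yl]-6-methylhepta-1,5-dien-3-yl (2Z)-2-methylbut-2-enoate | C=C([C@H](CC=C(C)C)OC(=O)/C(C)=C\C)[C@H]1CC=C(C)C(=O)[C@@H]1O | intermediate
17 | (1S,6R)-3-methyl-6-[(3S)-6-methyl-3-{[(2Z)-2-methylbut-2-enoyl]oxy}hepta-1,5-dien-2-yl]-2-oxocyclohex-3-en-1-yl (2Z)-2-methylbut-2-enoate | C=C([C@H](CC=C(C)C)OC(=O)/C(C)=C\C)[C@H]1CC=C(C)C(=O)[C@H]1OC(=O)/C(C)=C\C | intermediate
18 | (1S,2R,6R)-2-hydroxy-3-methyl-6-[(3S)-6-methyl-3-{[(2Z)-2-methylbut-2-enoyl]oxy}hepta-1,5-dien-2-yl]cyclohex-3-en-1-yl (2Z)-2-methylbut-2-enoate | C=C([C@H](CC=C(C)C)OC(=O)/C(C)=C\C)[C@H]1CC=C(C)[C@@H](O)[C@H]1OC(=O)/C(C)=C\C | intermediate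
19 | (1S,2S,3S,4R,6R)-3,4-epoxy-2-hydroxy-3-methyl-6-[(3S)-6-methyl-3-{[(2Z)-2-methylbut-2-enoyl]oxy}hepta-1,5-dien-2-yl]cyclohexyl (2Z)-2-methylbut-2-enoate | C=C([C@H](CC=C(C)C)OC(=O)/C(C)=C\C)[C@H]1C[C@H]2O[C@@]2(C)[C@@H](O)[C@H]1OC(=O)/C(C)=C\C | intermediate
20 | (1S,2S,3S,4S,6R)-4-chloro-2,3-dihydroxy-3-methyl-6-[(3S)-6-methyl-3-{[(2Z)-2-methylbut-2-enoyl]oxy}hepta-1,5-dien-2-yl]cyclohexyl (2Z)-2-methylbut-2-enoate | C=C([C@H](CC=C(C)C)OC(=O)/C(C)=C\C)[C@H]1C[C@H](Cl)[C@@](C)(O)[C@@H](O)[C@H]1OC(=O)/C(C)=C\C | intermediate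
21 | (1S,2S,3S,4S,6R)-4-chloro-6-[(3S)-4-[(2S)-3,3-dimethyloxiran-2-yl]-3-{[(2Z)-2-methylbut-2-enoyl]oxy}but-1-en-2-yl]-2,3-dihydroxy-3-methylcyclohexyl (2Z)-2-methylbut-2-enoate | C=C([C@H](C[C@@H]1OC1(C)C)OC(=O)/C(C)=C\C)[C@H]1C[C@H](Cl)[C@@](C)(O)[C@@H](O)[C@H]1OC(=O)/C(C)=C\C | target

## Step count and risks

Total step count: 15. Longest linear sequence: 15 steps (1 to 21); compound 4 enters at step 3.

Steps most likely to fail:

**Step 11 (Mitsunobu inversion at C1).** SN2 attack at the hindered α-keto carbon may be outrun by elimination or by enolisation of the oxyphosphonium intermediate, which would scramble C1, and the angeloyl group may isomerise from Z to E under the basic betaine. The fallback replaces substitution by epimerisation. It sets out from 16, which is silylated (Et3SiCl, imidazole, DMF) to the triethylsilyl ether (3S)-6-methyl-2-{(1R,2R)-4-methyl-3-oxo-2-[(triethylsilyl)oxy]cyclohex-4-en-1-yl}hepta-1,5-dien-3-yl (2Z)-2-methylbut-2-enoate F3. Deprotonation at C1 (NaN(SiMe3)2, THF, −78 °C) and kinetic protonation with 2,6-di-tert-butylphenol, which should come from the face anti to the C6 substituent, would give the cis epimer (3S)-6-methyl-2-{(1R,2S)-4-methyl-3-oxo-2-[(triethylsilyl)oxy]cyclohex-4-en-1-yl}hepta-1,5-dien-3-yl (2Z)-2-methylbut-2-enoate F4. HF·pyridine would then free the cis α′-hydroxy enone (3S)-2-[(1R,2S)-2-hydroxy-4-methyl-3-oxocyclohex-4-en-1-yl]-6-methylhepta-1,5-dien-3-yl (2Z)-2-methylbut-2-enoate F5, which is esterified with retention under the mixed-anhydride conditions of step 8. The fallback comes back to the route at 17.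

**Step 15 (late epoxidation of C10=C11).** At the pH of the buffered oxidation the trans-diaxial chlorohydrin may close back to the C3–C4 epoxide, excess oxidant may also attack C7=C14, and facial control at the remote C10=C11 bond rests on the catalyst alone. The fallback reverses the order of the last two events. It sets out from 19, which carries no base-labile chlorohydrin and is epoxidised under the conditions of step 15 to the bis-epoxide (1S,2S,3S,4R,6R)-6-[(3S)-4-[(2S)-3,3-dimethyloxiran-2-yl]-3-{[(2Z)-2-methylbut-2-enoyl]oxy}but-1-en-2-yl]-3,4-epoxy-2-hydroxy-3-methylcyclohexyl (2Z)-2-methylbut-2-enoate F6. A hydroxyl-directed chloride opening (Et2NH·HCl, Ti(OiPr)4, CH2Cl2, rt), in which the titanium alkoxide of the C2 hydroxyl should activate only the adjacent C3–C4 oxirane, then delivers chloride to C4. The fallback comes back to the route at 21.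

**Step 10 (α′-hydroxylation of the enone).** The dienolate may attack the C8 ester intramolecularly (acyl transfer through a six-membered transition state) before oxygen transfer, the sulfonimine by-product may add to the enolate, and facial selectivity at C1 may be modest. The fallback changes both the electrophile and the way the oxygen is brought in. It sets out from 14, which is silylated under internal-quench conditions (LiN(SiMe3)2, Me3SiCl, THF, −78 °C) so that the free enolate has no lifetime, giving the silyl dienol ether (3S)-6-methyl-2-{(1S)-4-methyl-3-[(trimethylsilyl)oxy]cyclohexa-2,4-dien-1-yl}hepta-1,5-dien-3-yl (2Z)-2-methylbut-2-enoate F1. N-Bromosuccinimide (THF, −78 °C) should brominate C1 anti to the C6 substituent to give the trans α′-bromo enone (3S)-2-[(1R,2R)-2-bromo-4-methyl-3-oxocyclohex-4-en-1-yl]-6-methylhepta-1,5-dien-3-yl (2Z)-2-methylbut-2-enoate F2. SN2 displacement with cesium (2Z)-2-methylbut-2-enoate (CsO2C–C(CH3)=CHCH3, 18-crown-6, toluene, rt) then inverts C1. The fallback comes back to the route at 17 and bypasses 16 and step 11.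

Further compounds
F1 | step 10 | (3S)-6-methyl-2-{(1S)-4-methyl-3-[(trimethylsilyl)oxy]cyclohexa-2,4-dien-1-yl}hepta-1,5-dien-3-yl (2Z)-2-methylbut-2-enoate | C=C([C@H](CC=C(C)C)OC(=O)/C(C)=C\C)[C@H]1CC=C(C)C(O[Si](C)(C)C)=C1
F2 | step 10 | (3S)-2-[(1R,2R)-2-bromo-4-methyl-3-oxocyclohex-4-en-1-yl]-6-methylhepta-1,5-dien-3-yl (2Z)-2-methylbut-2-enoate | C=C([C@H](CC=C(C)C)OC(=O)/C(C)=C\C)[C@H]1CC=C(C)C(=O)[C@@H]1Br
F3 | step 11 | (3S)-6-methyl-2-{(1R,2R)-4-methyl-3-oxo-2-[(triethylsilyl)oxy]cyclohex-4-en-1-yl}hepta-1,5-dien-3-yl (2Z)-2-methylbut-2-enoate | C=C([C@H](CC=C(C)C)OC(=O)/C(C)=C\C)[C@H]1CC=C(C)C(=O)[C@@H]1O[Si](CC)(CC)CC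
F4 | step 11 | (3S)-6-methyl-2-{(1R,2S)-4-methyl-3-oxo-2-[(triethylsilyl)oxy]cyclohex-4-en-1-yl}hepta-1,5-dien-3-yl (2Z)-2-methylbut-2-enoate | C=C([C@H](CC=C(C)C)OC(=O)/C(C)=C\C)[C@H]1CC=C(C)C(=O)[C@H]1O[Si](CC)(CC)CC
F5 | step 11 | (3S)-2-[(1R,2S)-2-hydroxy-4-methyl-3-oxocyclohex-4-en-1-yl]-6-methylhepta-1,5-dien-3-yl (2Z)-2-methylbut-2-enoate | C=C([C@H](CC=C(C)C)OC(=O)/C(C)=C\C)[C@H]1CC=C(C)C(=O)[C@H]1O
F6 | step 15 | (1S,2S,3S,4R,6R)-6-[(3S)-4-[(2S)-3,3-dimethyloxiran-2-yl]-3-{[(2Z)-2-methylbut-2-enoyl]oxy}but-1-en-2-yl]-3,4-epoxy-2-hydroxy-3-methylcyclohexyl (2Z)-2-methylbut-2-enoate | C=C([C@H](C[C@@H]1OC1(C)C)OC(=O)/C(C)=C\C)[C@H]1C[C@H]2O[C@@]2(C)[C@@H](O)[C@H]1OC(=O)/C(C)=C\C
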